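## Analysis of the target

The target is a 1-aryl-1,2,3,4-tetrahydronaphthalene of the cyclolignan type. Aromatic ring A (6-methoxy, 7-hydroxy) is fused to carbocyclic ring B, C1 of ring B carries the pendant ring C (4-hydroxy-3-methoxyphenyl), and C2 and C3 each carry a CH2O arm. The C2 arm is esterified with (E)-p-coumaric acid; the C3 arm is a free primary alcohol. The three contiguous stereocentres are (1S,2R,3R): ring C, the C2 arm and the C3 arm are mutually trans and all equatorial on the half-chair of ring B, which is the thermodynamically preferred arrangement. Sensitive features are three free phenols on electron-rich rings, the doubly benzylic C1–H and above all the cinnamate ester, which excludes hydrogenolysis, strong hydride and strong base late in the route and can migrate to the neighbouring C3 carbinol. The central difficulty is that the two arms are nearly equivalent primary carbinols and the acyl group must end on the more hindered one, so the arms have to be born different. The strategy reads ring B as follows: C4, C3 and the C3 arm are the three carbons of an acrylate; C2 and its arm are the enol carbon pair of a 3,3-diarylpropanal whose only stereocentre is C1; the ring closes from a radical at C4a of ring A, so that the C3 arm arrives as an ester and the C2 arm as an aldehyde.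

## Retrosynthetic reasoning

**26 from 25.** The three phenolic O–Si bonds are cut last. Triisopropylsilyl ethers survive every earlier condition and leave under buffered fluoride, which is the mildest global deprotection for a molecule carrying a cinnamate next to a free carbinol.

**25 from 24 from 23.** The C3 carbinol is traced to a carboxylic acid (24) and that to a tert-butyl ester (23). Unveiling the C3 arm only after the C2 arm is acylated removes any need for a temporary protecting group on either arm. The forward steps must cleave one ester by acid and then reduce a free acid in the presence of a cinnamate.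

**23 from 19 and 22.** The ester C–O bond of the C2 arm is cut to alcohol 19 and the silylated cinnamic acid 22 (from 20). At this stage the C2 arm is the only hydroxyl in the molecule, so the acylation has no regiochemical problem.

**19 from 18.** The C2 carbinol comes from an aldehyde; a formyl group is reduced under conditions that leave a tert-butyl ester alone.

**18 from 13 and 12 (key disconnection).** Bonds C4–C4a and C2–C3 are cut together.
- This is the most simplifying cut: it removes ring B and two of the three stereocentres at once and leaves a precursor with one stereocentre and two simple partners.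
- The forward reaction is a radical cascade: a ring A radical at C4a adds to acrylate 12, and the resulting ester radical closes onto the enol carbon C2.
- The enol oxygen carries tin (13) rather than silicon, and the chain runs without a hydride. The last radical of the cascade is a nucleophilic α-oxy radical in the presence of excess acrylate; a hydride donor scarce enough to let the aryl radical reach the acrylate cannot also reduce that radical before it adds to a second acrylate. An O–Sn bond lets the radical end itself by fragmentation, which regenerates the chain carrier.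
- The halide is iodide, so that iodine abstraction by the stannyl radical outruns its reversible addition to 12.
- The acrylate is the tert-butyl ester because it directs the C3 ester equatorial, tolerates tert-butoxide equilibration and is later removed by acid.
- 13 is made in the flask from enol acetate 10 and the stannyl methoxide 11.

**10 from 9 from 8 from 7.** The enol acetate comes from aldehyde 9, the aldehyde from methyl ester 8, and the iodide from bromide 7. The halogen is exchanged at the saturated ester stage because an aldehyde or an enoate would react with the amine ligand of the exchange catalyst, and because a bromide is the safer spectator in the preceding rhodium step.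

**7 from 4 and 6.** The C1–ring C bond is cut. A rhodium-catalysed conjugate arylation of cinnamate 4 by boronate 6 sets C1, the only stereocentre that later steps cannot correct. The halogenated ring is placed on the enoate because ortho-halogenated arylboron reagents transmetalate poorly.

**4 from 2 and 3; 2 from 1; 6 from 5.** An olefination of aldehyde 2 with phosphonate 3 and two phenol silylations reach commercial materials.

## Alternatives that were turned down

**Alternative 1:** Both ring B bonds C2–C3 and C1–C8a are cut, back to the open-chain ester A1, in which a silylated 4-hydroxy-3-methoxycinnamyl unit is joined through oxygen to a silylated 4-hydroxy-3-methoxycinnamoyl unit.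
- Forward key step: a pyrylium photo-oxidant paired with a chiral imidodiphosphorimidate anion oxidises the styrene. Its β-carbon bonds to the α-carbon of the cinnamate, the benzylic C1 centre closes on ring A para to the methoxy group, and a hydrogen shift restores aromaticity, giving lactone A2.
- For it: A1 is only a few steps from simple cinnamyl building blocks, all three stereocentres and ring B form in one step, and the lactone differentiates the arms. In step count this alternative is stronger than the chosen route.
- Against it: a styrene radical cation must attack an electron-poor cinnamate. The ester tether prefers the conformer that cannot cyclise. The absolute configuration would depend on ion pairing of a chiral anion with a delocalised radical cation across a flexible tether. The trans-fused lactone A2 has an enolisable C2 and can slip to the cis fusion. Converting A2 to the target still needs lactone opening, masking of the C3 carbinol, two reductions, acylation and deprotection.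
- Comparison: the chosen route takes its absolute configuration from a well-established catalytic arylation and sets C2 and C3 under thermodynamic control.

**Alternative 2:** Only C4–C4a is cut. The precursor A3 already has C1, C2 and the coumarate, and carries an oxetan-3-yl group as the future C3.
- Forward key step: a metal triflate Lewis acid activates the oxetane, and the ring A carbon para to the free phenol opens one of the two diastereotopic CH2–O bonds, closing ring B and releasing the C3 carbinol to give A4, the di-O-acetyl derivative of the target.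
- For it: A4 is one deprotection from the target and the C3 arm never needs a protecting group. On endgame economy this alternative is clearly stronger.
- Against it: the work is moved into A3, whose C1/C2 stereodiad with an oxetanyl substituent and an acylated arm is itself a multi-step asymmetric problem that the key step does not address. Which CH2 of the oxetane is attacked decides C3 and is left to substrate control. A Lewis acid acting on a 1,4-diol monoester invites acyl migration and participation by the ester carbonyl. Two aryl acetates must finally be removed selectively beside an alkyl cinnamate.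
- Comparison: the chosen route offers a precursor with a single stereocentre that is reachable by routine reactions, so the uncertainty is concentrated in one step.

**Alternative 3:** C3–C4 is cut. The precursor A5 carries a para-hydroxybenzyl alcohol on ring A and an aldehyde chain with C1 and C2 already in place.
- Forward key step: a diarylprolinol silyl ether with weak acid dehydrates the benzyl alcohol to the quinone methide, and the enamine carbon C3 adds to C4, giving aldehyde A6.
- For it: the conditions are mild and metal-free, the ring A phenol serves as the activating group, the arms emerge differentiated (formyl on C3, benzyl ether on C2), and C3 can be equilibrated to trans. On thermodynamic control of C3 it is as strong as the chosen route, and the count of steps after the key step is about the same.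
- Against it: A5 again needs the C1/C2 diad before the key step. A terminal quinone methide is generated slowly from a primary benzylic alcohol and is prone to oligomerise or add water. The chiral amine is largely redundant for an epimerisable centre. The benzyl ether has to be exchanged before acylation.
- Comparison: the chosen route creates C2 and C3 in the key step itself from a simpler precursor.

Key step: step 8

## Remarks before the steps

- Ring positions are numbered as in the analysis: C1 bears ring C, C2 and C3 bear the arms, C4 is the methylene, C4a and C8a are the fusion atoms.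
- Compound 1 is taken as the commercial 6-bromo isomer; direct bromination of isovanillin is not used, because it places bromine between the formyl and hydroxyl groups.
- Enol derivatives 10 and 13 are expected as E/Z mixtures; the E isomer is drawn, and both isomers converge in step 8.
- In step 4 the antipode of the diene ligand that delivers the (S) ester is used; both antipodes are available, and the sense is to be confirmed on the first batch.

## Steps

**Step 1**
Reactants: 1 2-bromo-5-hydroxy-4-methoxybenzaldehyde
Product: 2 2-bromo-4-methoxy-5-(triisopropylsilyloxy)benzaldehyde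
Conditions: TIPSCl, imidazole, DMF, rt
Reagents that add atoms: triisopropylsilyl chloride, CC(C)[Si](Cl)(C(C)C)C(C)C
Why: Imidazole-promoted silylation of a phenol; the triisopropylsilyl ether is chosen because it resists the aqueous base of step 4 and the alkoxide of step 8 and leaves with fluoride at the end.

**Step 2**
Reactants: 2 2-bromo-4-methoxy-5-(triisopropylsilyloxy)benzaldehyde; 3 trimethyl phosphonoacetate
Product: 4 methyl (E)-3-[2-bromo-4-methoxy-5-(triisopropylsilyloxy)phenyl]prop-2-enoate
Conditions: NaH, THF, 0 °C → rt
Reagents that add atoms: none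
Why: Horner–Wadsworth–Emmons olefination; the stabilised phosphonate anion should give the E-enoate.

**Step 3**
Reactants: 5 2-methoxy-4-(4,4,5,5-tetramethyl-1,3,2-dioxaborolan-2-yl)phenol
Product: 6 2-[3-methoxy-4-(triisopropylsilyloxy)phenyl]-4,4,5,5-tetramethyl-1,3,2-dioxaborolane
Conditions: TIPSCl, imidazole, DMF, rt
Reagents that add atoms: triisopropylsilyl chloride, CC(C)[Si](Cl)(C(C)C)C(C)C
Why: Phenol silylation; the pinacol boronate is inert to these conditions.

**Step 4**
Reactants: 4 methyl (E)-3-[2-bromo-4-methoxy-5-(triisopropylsilyloxy)phenyl]prop-2-enoate; 6 2-[3-methoxy-4-(triisopropylsilyloxy)phenyl]-4,4,5,5-tetramethyl-1,3,2-dioxaborolane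
Product: 7 methyl (3S)-3-[2-bromo-4-methoxy-5-(triisopropylsilyloxy)phenyl]-3-[3-methoxy-4-(triisopropylsilyloxy)phenyl]propanoate
Conditions: [RhCl(C2H4)2]2 (2.5 mol %), 2,5-diphenylbicyclo[2.2.2]octa-2,5-diene (one antipode, 5.5 mol %), aq. K3PO4, 1,4-dioxane/H2O, 50 °C
Reagents that add atoms: none
Why: Hayashi–Miyaura asymmetric 1,4-addition: the aryl–rhodium species formed by transmetalation inserts the enoate and water protonates the resulting rhodium enolate, the chiral diene selecting the enoate face and so setting C1 as S. The ethylene precatalyst is used because a cyclooctadiene precatalyst would compete as an achiral diene, and the aryl bromide is expected to be inert to rhodium under these conditions.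

**Step 5**
Reactants: 7 methyl (3S)-3-[2-bromo-4-methoxy-5-(triisopropylsilyloxy)phenyl]-3-[3-methoxy-4-(triisopropylsilyloxy)phenyl]propanoate
Product: 8 methyl (3S)-3-[2-iodo-4-methoxy-5-(triisopropylsilyloxy)phenyl]-3-[3-methoxy-4-(triisopropylsilyloxy)phenyl]propanoate
Conditions: CuI (10 mol %), trans-N,N'-dimethylcyclohexane-1,2-diamine (20 mol %), NaI, 1,4-dioxane, 110 °C
Reagents that add atoms: sodium iodide, [Na+].[I-]
Why: Copper–diamine-catalysed aromatic Finkelstein reaction, driven by precipitation of NaBr from dioxane; the ester and silyl ethers are inert and the stereocentre is not acidic.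

**Step 6**
Reactants: 8 methyl (3S)-3-[2-iodo-4-methoxy-5-(triisopropylsilyloxy)phenyl]-3-[3-methoxy-4-(triisopropylsilyloxy)phenyl]propanoate
Product: 9 (3S)-3-[2-iodo-4-methoxy-5-(triisopropylsilyloxy)phenyl]-3-[3-methoxy-4-(triisopropylsilyloxy)phenyl]propanal
Conditions: i-Bu2AlH (1.1 equiv), CH2Cl2, −78 °C; MeOH, aq. potassium sodium tartrate
Reagents that add atoms: none
Why: Low-temperature partial reduction of a methyl ester to the aldehyde; at −78 °C over-reduction is held back and the aryl iodide is not touched.

**Step 7**
Reactants: 9 (3S)-3-[2-iodo-4-methoxy-5-(triisopropylsilyloxy)phenyl]-3-[3-methoxy-4-(triisopropylsilyloxy)phenyl]propanal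
Product: 10 (1E,3S)-3-[2-iodo-4-methoxy-5-(triisopropylsilyloxy)phenyl]-3-[3-methoxy-4-(triisopropylsilyloxy)phenyl]prop-1-en-1-yl acetate
Conditions: Ac2O, KOAc, Et3N, 110 °C
Reagents that add atoms: acetic anhydride, CC(=O)OC(C)=O
Why: O-Acetylation of the aldehyde enol under acetate and amine base (enol acetate formation); only C2 is enolisable, and the non-acidic C1 centre is untouched.

**Step 8**
Reactants: 10 (1E,3S)-3-[2-iodo-4-methoxy-5-(triisopropylsilyloxy)phenyl]-3-[3-methoxy-4-(triisopropylsilyloxy)phenyl]prop-1-en-1-yl acetate; 11 tributyltin methoxide (Bu3SnOMe); 12 tert-butyl acrylate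
Product: 18 tert-butyl (1S,2R,3R)-2-formyl-6-methoxy-1-[3-methoxy-4-(triisopropylsilyloxy)phenyl]-7-(triisopropylsilyloxy)-1,2,3,4-tetrahydronaphthalene-3-carboxylate, via stannyl enol ether 13 (not isolated), via aryl radical 14 (not isolated), via ester radical 15 (not isolated), via stannyloxy radical 16 (not isolated), via C3 epimer 17 (not isolated)
Conditions: Bu3SnOMe (1.0 equiv), PhH, 60 °C, MeOAc removed; then tert-butyl acrylate (8 equiv), AIBN (0.2 equiv in portions), PhH (dilute), 80 °C; KF on silica; then t-BuOK (0.2 equiv), t-BuOH/THF, 0 °C → rt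
Reagents that add atoms: none
Why: Proposed new method: acyl transfer from 10 to Bu3SnOMe gives the stannyl enol ether 13, and a Bu3Sn radical (released when an initiator radical alkylates 13) abstracts iodine from C4a to give the σ-radical 14, which has only 4-exo or 5-endo options inside the molecule and so adds to the CH2 terminus of 12 (bond C4–C4a), giving the electrophilic ester radical 15. Radical 15 closes ring B by a polarity-matched 6-exo-trig attack of C3 on the electron-rich enol carbon C2, and the α-stannyloxy radical 16 then loses Bu3Sn by β-scission, which leaves the C2 formyl group and carries the chain without any hydride. The closest known reaction types are the radical alkylation of ketone stannyl enolates by halides, including their three-component coupling with electron-poor alkenes, and aryl radical additions to acrylates followed by 6-exo closure onto a pendant alkene; new here are the aldehyde-derived stannyl enolate, the aryl iodide as chain partner and the intramolecular second stage. A tin hydride chain with a silyl enol ether is avoided on kinetic grounds, because the hydride would have to be scarce for 14 to reach the acrylate yet plentiful for the nucleophilic α-oxy radical to be reduced before it adds to the excess acrylate, whereas fragmentation of 16 is unimolecular; the iodide is needed because Bu3Sn radicals otherwise rest as reversible adducts of 12 and start oligomer chains that alkylate 13. C2 is set in a chair-like transition state in which the C1–H bond lies near the plane of the enol double bond (allylic strain), so that ring C and the enol carbon both sit equatorial and the new bond forms trans to ring C. C3 is set by the tert-butyl ester preferring the equatorial side of the same chair, the 2,3-cis epimer 17 being the expected minor product. Because C2 is now α to an aldehyde and C3 α to an ester while C1 is not acidic, the closing t-BuOK treatment equilibrates both centres to the all-equatorial isomer 18, and tert-butoxide cannot transesterify a tert-butyl ester. The step needs capture of 14 by 12 ahead of solvent, ring closure of 15 ahead of a second acrylate addition and fragmentation of 16 ahead of acrylate addition, which a moderate acrylate concentration, high dilution of 13 and the absence of any hydrogen donor are meant to secure.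

**Step 9**
Reactants: 18 tert-butyl (1S,2R,3R)-2-formyl-6-methoxy-1-[3-methoxy-4-(triisopropylsilyloxy)phenyl]-7-(triisopropylsilyloxy)-1,2,3,4-tetrahydronaphthalene-3-carboxylate
Product: 19 tert-butyl (1S,2R,3R)-2-(hydroxymethyl)-6-methoxy-1-[3-methoxy-4-(triisopropylsilyloxy)phenyl]-7-(triisopropylsilyloxy)-1,2,3,4-tetrahydronaphthalene-3-carboxylate
Conditions: NaBH4, MeOH/THF, −20 → 0 °C
Reagents that add atoms: none
Why: Chemoselective borohydride reduction of an aldehyde beside an ester; the tert-butyl ester is too hindered to lactonise with the new carbinol, and C2 is fixed from here on.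

**Step 10**
Reactants: 20 (E)-p-coumaric acid
Product: 22 (E)-3-[4-(triisopropylsilyloxy)phenyl]prop-2-enoic acid, via silyl ester 21 (not isolated)
Conditions: TIPSCl (2.3 equiv), imidazole, DMF, rt; then K2CO3, MeOH/THF/H2O, rt; citric acid
Reagents that add atoms: triisopropylsilyl chloride, CC(C)[Si](Cl)(C(C)C)C(C)C
Why: Silylation of phenol and acid followed by selective hydrolysis of the silyl ester 21, which is far more labile than the aryl silyl ether.

**Step 11**
Reactants: 19 tert-butyl (1S,2R,3R)-2-(hydroxymethyl)-6-methoxy-1-[3-methoxy-4-(triisopropylsilyloxy)phenyl]-7-(triisopropylsilyloxy)-1,2,3,4-tetrahydronaphthalene-3-carboxylate; 22 (E)-3-[4-(triisopropylsilyloxy)phenyl]prop-2-enoic acid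
Product: 23 tert-butyl (1S,2R,3R)-6-methoxy-1-[3-methoxy-4-(triisopropylsilyloxy)phenyl]-7-(triisopropylsilyloxy)-2-({(E)-3-[4-(triisopropylsilyloxy)phenyl]prop-2-enoyl}oxymethyl)-1,2,3,4-tetrahydronaphthalene-3-carboxylate
Conditions: EDC·HCl, DMAP, CH2Cl2, 0 °C → rt
Reagents that add atoms: none
Why: Steglich-type carbodiimide esterification of a primary alcohol; the C2 carbinol is the only hydroxyl present, so the acyl group is placed without a selectivity problem.

**Step 12**
Reactants: 23 tert-butyl (1S,2R,3R)-6-methoxy-1-[3-methoxy-4-(triisopropylsilyloxy)phenyl]-7-(triisopropylsilyloxy)-2-({(E)-3-[4-(triisopropylsilyloxy)phenyl]prop-2-enoyl}oxymethyl)-1,2,3,4-tetrahydronaphthalene-3-carboxylate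
Product: 24 (1S,2R,3R)-6-methoxy-1-[3-methoxy-4-(triisopropylsilyloxy)phenyl]-7-(triisopropylsilyloxy)-2-({(E)-3-[4-(triisopropylsilyloxy)phenyl]prop-2-enoyl}oxymethyl)-1,2,3,4-tetrahydronaphthalene-3-carboxylic acid
Conditions: CF3CO2H/CH2Cl2 (1:4), anisole, 0 °C → rt
Reagents that add atoms: none
Why: Acidolysis of a tert-butyl ester with loss of isobutene; the primary alkyl cinnamate and the aryl silyl ethers are stable to this acid, and anisole is present to intercept any tert-butyl cation before it reaches the electron-rich rings.

**Step 13**
Reactants: 24 (1S,2R,3R)-6-methoxy-1-[3-methoxy-4-(triisopropylsilyloxy)phenyl]-7-(triisopropylsilyloxy)-2-({(E)-3-[4-(triisopropylsilyloxy)phenyl]prop-2-enoyl}oxymethyl)-1,2,3,4-tetrahydronaphthalene-3-carboxylic acid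
Product: 25 [(1S,2R,3R)-3-(hydroxymethyl)-6-methoxy-1-[3-methoxy-4-(triisopropylsilyloxy)phenyl]-7-(triisopropylsilyloxy)-1,2,3,4-tetrahydronaphthalen-2-yl]methyl (E)-3-[4-(triisopropylsilyloxy)phenyl]prop-2-enoate
Conditions: BH3·THF, THF, 0 °C → rt; MeOH
Reagents that add atoms: none
Why: Borane reduces a free carboxylic acid through its acyloxyborane much faster than it attacks an ester or an electron-poor conjugated alkene; the medium is not basic, so the coumarate should stay on the C2 arm.

**Step 14**
Reactants: 25 [(1S,2R,3R)-3-(hydroxymethyl)-6-methoxy-1-[3-methoxy-4-(triisopropylsilyloxy)phenyl]-7-(triisopropylsilyloxy)-1,2,3,4-tetrahydronaphthalen-2-yl]methyl (E)-3-[4-(triisopropylsilyloxy)phenyl]prop-2-enoate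
Product: 26 [(1S,2R,3R)-7-hydroxy-1-(4-hydroxy-3-methoxyphenyl)-3-(hydroxymethyl)-6-methoxy-1,2,3,4-tetrahydronaphthalen-2-yl]methyl (E)-3-(4-hydroxyphenyl)prop-2-enoate (CNP0403384.1)
Conditions: Bu4NF/AcOH (1:1), THF, 0 °C → rt
Reagents that add atoms: none
Why: Fluoride cleavage of three aryl silyl ethers; acetic acid buffers the medium so that neither phenoxide nor alkoxide builds up, which protects the ester from cleavage and from migration to the C3 carbinol.

## Compound list

1 | 2-bromo-5-hydroxy-4-methoxybenzaldehyde | O=Cc1cc(O)c(OC)cc1Br | starting material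
2 | 2-bromo-4-methoxy-5-(triisopropylsilyloxy)benzaldehyde | O=Cc1cc(O[Si](C(C)C)(C(C)C)C(C)C)c(OC)cc1Br | intermediate
3 | trimethyl phosphonoacetate | COC(=O)CP(=O)(OC)OC | starting material
4 | methyl (E)-3-[2-bromo-4-methoxy-5-(triisopropylsilyloxy)phenyl]prop-2-enoate | COC(=O)/C=C/c1cc(O[Si](C(C)C)(C(C)C)C(C)C)c(OC)cc1Br | intermediate
5 | 2-methoxy-4-(4,4,5,5-tetramethyl-1,3,2-dioxaborolan-2-yl)phenol | COc1cc(B2OC(C)(C)C(C)(C)O2)ccc1O | starting material
6 | 2-[3-methoxy-4-(triisopropylsilyloxy)phenyl]-4,4,5,5-tetramethyl-1,3,2-dioxaborolane | COc1cc(B2OC(C)(C)C(C)(C)O2)ccc1O[Si](C(C)C)(C(C)C)C(C)C | intermediate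
7 | methyl (3S)-3-[2-bromo-4-methoxy-5-(triisopropylsilyloxy)phenyl]-3-[3-methoxy-4-(triisopropylsilyloxy)phenyl]propanoate | COc1cc([C@H](CC(=O)OC)c2cc(O[Si](C(C)C)(C(C)C)C(C)C)c(OC)cc2Br)ccc1O[Si](C(C)C)(C(C)C)C(C)C | intermediate
8 | methyl (3S)-3-[2-iodo-4-methoxy-5-(triisopropylsilyloxy)phenyl]-3-[3-methoxy-4-(triisopropylsilyloxy)phenyl]propanoate | COc1cc([C@H](CC(=O)OC)c2cc(O[Si](C(C)C)(C(C)C)C(C)C)c(OC)cc2I)ccc1O[Si](C(C)C)(C(C)C)C(C)C | intermediate
9 | (3S)-3-[2-iodo-4-methoxy-5-(triisopropylsilyloxy)phenyl]-3-[3-methoxy-4-(triisopropylsilyloxy)phenyl]propanal | COc1cc([C@H](CC=O)c2cc(O[Si](C(C)C)(C(C)C)C(C)C)c(OC)cc2I)ccc1O[Si](C(C)C)(C(C)C)C(C)C | intermediate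
10 | (1E,3S)-3-[2-iodo-4-methoxy-5-(triisopropylsilyloxy)phenyl]-3-[3-methoxy-4-(triisopropylsilyloxy)phenyl]prop-1-en-1-yl acetate | COc1cc([C@H](/C=C/OC(C)=O)c2cc(O[Si](C(C)C)(C(C)C)C(C)C)c(OC)cc2I)ccc1O[Si](C(C)C)(C(C)C)C(C)C | intermediate
11 | tributyltin methoxide | CCCC[Sn](CCCC)(CCCC)OC | starting material
12 | tert-butyl acrylate | C=CC(=O)OC(C)(C)C | starting material
13 | tributylstannyl enol ether of aldehyde 9 (E drawn) | COc1cc([C@H](/C=C/O[Sn](CCCC)(CCCC)CCCC)c2cc(O[Si](C(C)C)(C(C)C)C(C)C)c(OC)cc2I)ccc1O[Si](C(C)C)(C(C)C)C(C)C | intermediate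
14 | C4a aryl radical derived from 13 | COc1cc([C@H](/C=C/O[Sn](CCCC)(CCCC)CCCC)c2cc(O[Si](C(C)C)(C(C)C)C(C)C)c(OC)c[c]2)ccc1O[Si](C(C)C)(C(C)C)C(C)C | intermediate
15 | α-ester radical formed from 14 and 12 | COc1cc([C@H](/C=C/O[Sn](CCCC)(CCCC)CCCC)c2cc(O[Si](C(C)C)(C(C)C)C(C)C)c(OC)cc2C[CH]C(=O)OC(C)(C)C)ccc1O[Si](C(C)C)(C(C)C)C(C)C | intermediate
16 | cyclised α-stannyloxy radical | COc1cc([C@H]2c3cc(O[Si](C(C)C)(C(C)C)C(C)C)c(OC)cc3C[C@@H](C(=O)OC(C)(C)C)[C@@H]2[CH]O[Sn](CCCC)(CCCC)CCCC)ccc1O[Si](C(C)C)(C(C)C)C(C)C | intermediate
17 | tert-butyl (1S,2R,3S)-2-formyl-6-methoxy-1-[3-methoxy-4-(triisopropylsilyloxy)phenyl]-7-(triisopropylsilyloxy)-1,2,3,4-tetrahydronaphthalene-3-carboxylate (2,3-cis epimer) | COc1cc([C@H]2c3cc(O[Si](C(C)C)(C(C)C)C(C)C)c(OC)cc3C[C@H](C(=O)OC(C)(C)C)[C@@H]2C=O)ccc1O[Si](C(C)C)(C(C)C)C(C)C | intermediate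
18 | tert-butyl (1S,2R,3R)-2-formyl-6-methoxy-1-[3-methoxy-4-(triisopropylsilyloxy)phenyl]-7-(triisopropylsilyloxy)-1,2,3,4-tetrahydronaphthalene-3-carboxylate | COc1cc([C@H]2c3cc(O[Si](C(C)C)(C(C)C)C(C)C)c(OC)cc3C[C@@H](C(=O)OC(C)(C)C)[C@@H]2C=O)ccc1O[Si](C(C)C)(C(C)C)C(C)C | intermediate
19 | tert-butyl (1S,2R,3R)-2-(hydroxymethyl)-6-methoxy-1-[3-methoxy-4-(triisopropylsilyloxy)phenyl]-7-(triisopropylsilyloxy)-1,2,3,4-tetrahydronaphthalene-3-carboxylate | COc1cc([C@H]2c3cc(O[Si](C(C)C)(C(C)C)C(C)C)c(OC)cc3C[C@@H](C(=O)OC(C)(C)C)[C@@H]2CO)ccc1O[Si](C(C)C)(C(C)C)C(C)C | intermediate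
20 | (E)-p-coumaric acid | O=C(O)/C=C/c1ccc(O)cc1 | starting material
21 | triisopropylsilyl (E)-3-[4-(triisopropylsilyloxy)phenyl]prop-2-enoate | CC(C)[Si](OC(=O)/C=C/c1ccc(O[Si](C(C)C)(C(C)C)C(C)C)cc1)(C(C)C)C(C)C | intermediate
22 | (E)-3-[4-(triisopropylsilyloxy)phenyl]prop-2-enoic acid | O=C(O)/C=C/c1ccc(O[Si](C(C)C)(C(C)C)C(C)C)cc1 | intermediate
23 | tert-butyl (1S,2R,3R)-6-methoxy-1-[3-methoxy-4-(triisopropylsilyloxy)phenyl]-7-(triisopropylsilyloxy)-2-({(E)-3-[4-(triisopropylsilyloxy)phenyl]prop-2-enoyl}oxymethyl)-1,2,3,4-tetrahydronaphthalene-3-carboxylate | COc1cc([C@H]2c3cc(O[Si](C(C)C)(C(C)C)C(C)C)c(OC)cc3C[C@@H](C(=O)OC(C)(C)C)[C@@H]2COC(=O)/C=C/c2ccc(O[Si](C(C)C)(C(C)C)C(C)C)cc2)ccc1O[Si](C(C)C)(C(C)C)C(C)C | intermediate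
24 | (1S,2R,3R)-6-methoxy-1-[3-methoxy-4-(triisopropylsilyloxy)phenyl]-7-(triisopropylsilyloxy)-2-({(E)-3-[4-(triisopropylsilyloxy)phenyl]prop-2-enoyl}oxymethyl)-1,2,3,4-tetrahydronaphthalene-3-carboxylic acid | COc1cc([C@H]2c3cc(O[Si](C(C)C)(C(C)C)C(C)C)c(OC)cc3C[C@@H](C(=O)O)[C@@H]2COC(=O)/C=C/c2ccc(O[Si](C(C)C)(C(C)C)C(C)C)cc2)ccc1O[Si](C(C)C)(C(C)C)C(C)C | intermediate
25 | [(1S,2R,3R)-3-(hydroxymethyl)-6-methoxy-1-[3-methoxy-4-(triisopropylsilyloxy)phenyl]-7-(triisopropylsilyloxy)-1,2,3,4-tetrahydronaphthalen-2-yl]methyl (E)-3-[4-(triisopropylsilyloxy)phenyl]prop-2-enoate | COc1cc([C@H]2c3cc(O[Si](C(C)C)(C(C)C)C(C)C)c(OC)cc3C[C@@H](CO)[C@@H]2COC(=O)/C=C/c2ccc(O[Si](C(C)C)(C(C)C)C(C)C)cc2)ccc1O[Si](C(C)C)(C(C)C)C(C)C | intermediate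
26 | [(1S,2R,3R)-7-hydroxy-1-(4-hydroxy-3-methoxyphenyl)-3-(hydroxymethyl)-6-methoxy-1,2,3,4-tetrahydronaphthalen-2-yl]methyl (E)-3-(4-hydroxyphenyl)prop-2-enoate | COc1cc([C@H]2c3cc(O)c(OC)cc3C[C@@H](CO)[C@@H]2COC(=O)/C=C/c2ccc(O)cc2)ccc1O | target

## Step count and least certain steps

Total: 14 steps. Longest linear sequence: 12 steps (1, 2, 4, 5, 6, 7, 8, 9, 11, 12, 13, 14).

**Step 8 (key step, proposed new method).** Several processes can divert the chain:
- addition of the α-stannyloxy radical 16 to a second acrylate before it fragments;
- telomerisation of ester radical 15 with acrylate before ring closure;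
- the stannyl enolate resting in its carbon-bound form;
- ionic aldol addition of 13 to the aldehyde product as it accumulates.

All stem from running an electron-poor alkene in excess beside a nucleophilic enolate and a nucleophilic late radical. Fallback by known reactions, setting out from 8 and returning at 19:
- Heck coupling of 8 with 12 (Pd(OAc)2, P(o-tol)3, Et3N, DMF, 90 °C) should give the cinnamate diester F1.
- Hydrogenation (H2, Pd on carbon, EtOAc) should give the saturated diester F2.
- Double deprotonation with i-Pr2NLi at −78 °C and oxidation of the dienolate with I2 (intramolecular oxidative enolate coupling) should close ring B between the two ester α-carbons; equilibration with t-BuOK then gives the all-trans diester F3.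
- LiBH4 in THF at 0 °C should reduce the methyl ester of F3 and leave the tert-butyl ester, giving 19.

**Step 4.** Insertion may be slow next to the ortho bromine, the electron-rich boronate may protodeboronate, an aryl silyl ether may be lost in aqueous base, or face selectivity may be insufficient. Fallback from 4 and 6, returning at 7: run the addition with the more active achiral catalyst [Rh(OH)(cod)]2 to obtain the racemic ester F4, then separate the enantiomers by preparative chromatography on a chiral stationary phase to obtain 7.

**Step 5.** Halide exchange is an equilibrium and may stop short at the hindered position, leaving bromide that would be a chain-breaking passenger in step 8. Fallback from 7, returning at 8: palladium-catalysed stannylation (Me3SnSnMe3, Pd(PPh3)4, toluene, 100 °C) to the arylstannane F5, then ipso-iododestannylation with I2 in CH2Cl2 at 0 °C to give 8.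

**Step 13.** Borane may begin to hydroborate the cinnamate double bond or reduce the cinnamate ester if the acid is slow to react. Fallback from 24, returning at 25: activate the acid with isobutyl chloroformate and N-methylmorpholine at −15 °C to the mixed anhydride F6 (not isolated), then reduce with NaBH4 in THF/H2O at 0 °C, a nucleophilic hydride that attacks only the activated carbonyl.

**Step 14.** The cinnamate may migrate to the free C3 carbinol or be cleaved if the fluoride medium becomes basic. Fallback from 24, returning at 26: reverse the order. Desilylate the acid 24 with buffered Bu4NF while no free aliphatic hydroxyl is present, giving the triphenol acid F7; then reduce the carboxylic acid of F7 with excess BH3·THF (the phenols being released from their borates on work-up) to give 26 under non-basic conditions.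

## Further compounds

F1 | step 8 | methyl (3S)-3-{2-[(E)-3-tert-butoxy-3-oxoprop-1-enyl]-4-methoxy-5-(triisopropylsilyloxy)phenyl}-3-[3-methoxy-4-(triisopropylsilyloxy)phenyl]propanoate | COc1cc([C@H](CC(=O)OC)c2cc(O[Si](C(C)C)(C(C)C)C(C)C)c(OC)cc2/C=C/C(=O)OC(C)(C)C)ccc1O[Si](C(C)C)(C(C)C)C(C)C
F2 | step 8 | methyl (3S)-3-[2-(3-tert-butoxy-3-oxopropyl)-4-methoxy-5-(triisopropylsilyloxy)phenyl]-3-[3-methoxy-4-(triisopropylsilyloxy)phenyl]propanoate | COc1cc([C@H](CC(=O)OC)c2cc(O[Si](C(C)C)(C(C)C)C(C)C)c(OC)cc2CCC(=O)OC(C)(C)C)ccc1O[Si](C(C)C)(C(C)C)C(C)C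
F3 | step 8 | 3-tert-butyl 2-methyl (1S,2R,3R)-6-methoxy-1-[3-methoxy-4-(triisopropylsilyloxy)phenyl]-7-(triisopropylsilyloxy)-1,2,3,4-tetrahydronaphthalene-2,3-dicarboxylate | COc1cc([C@H]2c3cc(O[Si](C(C)C)(C(C)C)C(C)C)c(OC)cc3C[C@@H](C(=O)OC(C)(C)C)[C@@H]2C(=O)OC)ccc1O[Si](C(C)C)(C(C)C)C(C)C
F4 | step 4 | racemic methyl 3-[2-bromo-4-methoxy-5-(triisopropylsilyloxy)phenyl]-3-[3-methoxy-4-(triisopropylsilyloxy)phenyl]propanoate | COc1cc(C(CC(=O)OC)c2cc(O[Si](C(C)C)(C(C)C)C(C)C)c(OC)cc2Br)ccc1O[Si](C(C)C)(C(C)C)C(C)C
F5 | step 5 | methyl (3S)-3-[4-methoxy-5-(triisopropylsilyloxy)-2-(trimethylstannyl)phenyl]-3-[3-methoxy-4-(triisopropylsilyloxy)phenyl]propanoate | COc1cc([C@H](CC(=O)OC)c2cc(O[Si](C(C)C)(C(C)C)C(C)C)c(OC)cc2[Sn](C)(C)C)ccc1O[Si](C(C)C)(C(C)C)C(C)C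
F6 | step 13 | isobutyl carbonic mixed anhydride of acid 24 | COc1cc([C@H]2c3cc(O[Si](C(C)C)(C(C)C)C(C)C)c(OC)cc3C[C@@H](C(=O)OC(=O)OCC(C)C)[C@@H]2COC(=O)/C=C/c2ccc(O[Si](C(C)C)(C(C)C)C(C)C)cc2)ccc1O[Si](C(C)C)(C(C)C)C(C)C
F7 | step 14 | (1S,2R,3R)-7-hydroxy-1-(4-hydroxy-3-methoxyphenyl)-2-{[(E)-3-(4-hydroxyphenyl)prop-2-enoyl]oxymethyl}-6-methoxy-1,2,3,4-tetrahydronaphthalene-3-carboxylic acid | COc1cc([C@H]2c3cc(O)c(OC)cc3C[C@@H](C(=O)O)[C@@H]2COC(=O)/C=C/c2ccc(O)cc2)ccc1O
A1 | alternative 1 | (E)-3-[4-(tert-butyldimethylsilyloxy)-3-methoxyphenyl]prop-2-enyl (E)-3-[4-(tert-butyldimethylsilyloxy)-3-methoxyphenyl]prop-2-enoate | COc1cc(/C=C/COC(=O)/C=C/c2ccc(O[Si](C)(C)C(C)(C)C)c(OC)c2)ccc1O[Si](C)(C)C(C)(C)C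
A2 | alternative 1 | trans-fused aryltetralin lactone with the carbonyl on C2 (bis-silyl ether) | COc1cc([C@H]2c3cc(O[Si](C)(C)C(C)(C)C)c(OC)cc3C[C@@H](COC4=O)[C@@H]24)ccc1O[Si](C)(C)C(C)(C)C
A3 | alternative 2 | open-chain oxetan-3-yl precursor with C1 and C2 set, ring A as free phenol, ring C and coumarate as acetates | COc1cc([C@@H](c2cc(O)c(OC)cc2)[C@@H](COC(=O)/C=C/c2ccc(OC(C)=O)cc2)C2COC2)ccc1OC(C)=O
A4 | alternative 2 | di-O-acetyl derivative of the target | COc1cc([C@H]2c3cc(O)c(OC)cc3C[C@@H](CO)[C@@H]2COC(=O)/C=C/c2ccc(OC(C)=O)cc2)ccc1OC(C)=O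
A5 | alternative 3 | open-chain aldehyde with a para-hydroxybenzyl alcohol on ring A and a C2 benzyloxymethyl group | COc1cc([C@@H](c2cc(O)c(OC)cc2CO)[C@@H](COCc2ccccc2)CC=O)ccc1O[Si](C)(C)C(C)(C)C
A6 | alternative 3 | all-trans 1-aryltetralin-3-carbaldehyde with C2 benzyloxymethyl | COc1cc([C@H]2c3cc(O)c(OC)cc3C[C@@H](C=O)[C@@H]2COCc2ccccc2)ccc1O[Si](C)(C)C(C)(C)C
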